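## Structural features

The target is a tetracycle: a dibenzo[b,f]oxepine (ring A = C1–C4 with C4a and C11a, seven-membered ring B with O5, ring C = C6–C9 with C5a and C9a) whose C10=C11 bond is shared with a 3,4-dihydro-2H-pyran (ring D). The pyran oxygen sits on C10 (ring C side) and the pyran CH2 on C11 (ring A side), so C10=C11 is a tetrasubstituted enol ether conjugated with both arenes. Ring A carries a free hydroxyl at C3 and a prenyl group at C2; ring C carries a free hydroxyl at C7, para to C9a. Ring D holds the only two stereocentres, bonded to each other: the quaternary ether carbon (methyl and 4-methylpent-3-enyl, S) and the carbinol carbon (S), with the hydroxyl trans to the methyl group. Fragile elements are the enol ether (acid), two trisubstituted alkenes (acid, electrophiles; hydrogenolysis is excluded), the ortho-prenylphenol (closes to a chroman under acid) and two electron-rich phenols (oxidation). The real difficulties are the fully regiodefined substitution of ring A, which electrophilic prenylation of a resorcinol does not deliver reliably, and the tertiary ether stereocentre inside a tetrasubstituted enol ether. The key step exploits the atom sequence C3(OH)–C4(H)–C4a(O-aryl)–C11a(C11)–C1(H)–C2(prenyl) of ring A, which is exactly the pattern that a vinylketene and an alkynyl ether assemble, with the ring C aryloxy group riding in on the alkyne.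

## Logic of the disconnections

35 ⇒ 34. The two phenolic O–H bonds are traced back to O–Si bonds. The phenols are the most acidic and most oxidisable sites, and fluoride is the one deprotection mode that spares the enol ether and both alkenes. Nothing is gained in skeleton, but every earlier basic or acidic step meets no free ArOH. The forward step must run near neutral.

34 ⇒ 33. The ring D bond between the pyran oxygen and the quaternary carbon is cut, and the C10=C11 π bond is returned to C10=O and C11–H. A configurationally defined tertiary ether is best made by backside opening of an epoxide, and the oxygen needed is already present as the C10 carbonyl. Ring D and the enol ether disappear, and both stereocentres are stored in one epoxide. The forward step demands attack of the carbonyl oxygen at the tertiary and not the secondary epoxide carbon, with inversion there and retention at the secondary carbon, under acid mild enough for alkenes and silyl ethers. This closure is an isomerisation, not a dehydration, and the inversion is the reason why the cis-epoxide from the (Z)-alcohol is required; a closure with retention from a diol would need the (E) series.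

33 ⇒ 28 + 31. The C11–CH2 bond is cut. C11 is the only enolisable position of 28 and the electrophile is a primary sulfonate. The achiral tricycle separates from the small chiral fragment, which makes the route convergent. The forward step demands alkylation at carbon and not at the enolate oxygen, and no attack on the epoxide; the C11 configuration is irrelevant because C11 becomes sp2.

31 ⇒ 30 ⇒ 29. The sulfonate S–O bond and then both epoxide C–O bonds are removed. A tartrate-controlled epoxidation of an allylic alcohol sets both centres in one step and touches only the 2,3-alkene. This reaches a commercial achiral terpene alcohol. The (Z) geometry fixes the relative configuration and the tartrate enantiomer the absolute one.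

28 ⇒ 26 ⇒ 24 ⇒ 23. The C10–C9a aryl ketone bond is cut back to an arylacetic acid, then the acid to its methyl ester and the ring A silyl ether to the phenol. The ring C carbon to be acylated is ortho to the bridging oxygen and para to the silyloxy group, the most nucleophilic and least hindered site, and the closure is intramolecular. Ring B is opened and a simple diaryl ether ester remains. The forward steps demand an acylation without strong Lewis acid and an ester cleavage without hydroxide attack on silicon.

23 ⇒ 19 + 9. Ring A is taken apart completely. Counted from 19, four ring bonds are new (C11a–C1, C3–C4, C4a–C11a, C2–C3); counted from the ketene stage the number is three. Every substituent of ring A is dictated by the two components, so the prenyl position is fixed by construction and the diaryl ether is carried in on the alkyne. Two simple open-chain or monocyclic pieces remain. The forward step demands that the 1,2-shift outruns carbene chemistry, that the [2+2] addition has the right orientation, and that the alkyne survives light.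

19 ⇒ 16 ⇒ 12 + 13, and 12 ⇒ 10 + 11. The C=N2 group is returned to CH2, then the acyl–alkenyl bond and the propargylic C–C bond are cut. Each cut follows a reliable polar or metal-mediated bond formation and ends at commercial C5, C2 and C4 pieces. The demands are site-selective enolisation at C3 and preservation of the (E)-enone and the skipped diene.

9 ⇒ 6 ⇒ 2 + 3, and 2 ⇒ 1. The alkyne is returned to a dichlorovinyl ether, the vinyl C–O bond is cut, and the silyl ether is removed. This is the standard route to alkynyl ethers from a hydroxyl compound and a C2 chlorocarbon. The silyl ether must survive a potassium phenoxide and an alkyllithium.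

## Other disconnections considered

Alternative 1: The cut goes through ring B at two bonds at once, the diaryl ether bond O5–C5a and the C10–C9a bond. Ring D is kept as δ-lactone A1 carrying ring A, and ring C is the aryne precursor, silyl triflate A2. In the forward step fluoride generates a chloro-alkoxy benzyne from A2, the phenoxide of A1 adds at the aryne carbon remote from chlorine, the aryl anion attacks the lactone carbonyl to close ring B, and acidic work-up dehydrates the lactol to the enol ether of tetracycle A3.
- In its favour: two bonds and ring B are made in one operation with high convergence. The tertiary oxygen is already bonded to C10 as the lactone, so the question of which epoxide carbon is attacked does not exist; on this point the alternative is better than the chosen plan.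
- Against it: the aryl anion must close a seven-membered ring in competition with proton transfer from the acidic lactone α-position. The chlorine that steers the aryne must later be removed in the presence of two trisubstituted alkenes and an enol ether. The acetal protecting groups call for acid at the end, where the ortho-prenylphenol and the enol ether are at risk. Ring A of A1 still needs a regiodefined prenyl group, which is the problem the benzannulation solves.
- Comparison: on structure the alternative secures ring D and leaves ring A unsolved; the chosen plan does the reverse. On mechanism an anionic cascade with a removable directing atom stands against a pericyclic cascade needing no directing group. On step economy the endgames are about equal, but A1 and A2 each need a longer synthesis than 19 and 9.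

Alternative 2: The cut is the C10=C11 bond itself. The precursor is keto ester A4, a tertiary alcohol benzoate whose ester carbonyl is C10 and whose aryl ketone carbonyl is C11. Low-valent titanium from TiCl3 and Zn couples the two carbonyls reductively to give dihydropyran A5; ring B is closed afterwards by an intramolecular C–O coupling between the ring A bromide and a ring C phenol.
- In its favour: the ester linkage presets the tertiary C–O bond with retention, so ring D regiochemistry and configuration are secure; this equals or exceeds the chosen plan. Rings A and C enter as separate, simple acyl components.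
- Against it: the electron-rich, hindered benzoate is a poor partner, so pinacol coupling of the aryl ketone may compete. Low-valent titanium is Lewis acidic and reducing towards the aryl bromide and silyl ethers. The later ring B closure must unmask one of four silyl ethers selectively and form a strained diaryl ether across a cis-diarylalkene. Ring A again needs a regiodefined prenyl group.
- Comparison: on mechanism a reductive metal coupling forms the enol ether directly, where the chosen plan forms it by proton loss after epoxide opening. On step economy the alternative is longer because of protecting-group traffic and the separate ring B closure.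

Alternative 3: The cut is the C11–C11a bond, traced back to a symmetrical xanthone. Addition of a lithiated 1,1-dibromoalkane bearing both stereocentres gives dibromo carbinol A6. n-BuLi then generates a β-oxido carbenoid whose 1,2-aryl shift expands the central ring to dibenzoxepinone A7, with the whole side chain already at C11.
- In its favour: the tricycle with its diaryl ether comes from a cheap symmetrical xanthone, so the aryl shift has no regiochemical ambiguity. No Friedel–Crafts acid is needed. C11 is alkylated by construction, so alkylation at oxygen cannot occur; on these points the alternative is better than the chosen plan. Ring D is then closed with retention from a differentiated diol, which is also secure.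
- Against it: the prenyl group is missing and must be introduced late, ortho to one of two nearly equivalent aryl oxygens, with no reliable control. A β-silyloxy carbenoid is prone to elimination, and the vinylogous-ester-like xanthone carbonyl is a sluggish electrophile.
- Comparison: on structure it solves rings B and D and fails on ring A, the reverse of the chosen plan. On mechanism a carbenoid rearrangement stands against a pericyclic cascade. On step economy the core is shorter, but the side-chain dibromide and the late prenylation with its selectivity losses outweigh that gain.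

Key step: step 7

Remark on the chemistry: atom labels follow dibenzo[b,f]oxepine numbering as used above; the ring D stereocentres are taken as (S) at the quaternary carbon and (S) at the carbinol carbon, as read from the target SMILES.

## Route

Step 1
Reactants: 1 resorcinol
Product: 2 3-(triisopropylsilyloxy)phenol
Conditions: i-Pr3SiCl (1 equiv), imidazole, DMF, 0 °C to rt; 1 in threefold excess
Reagents that add atoms: triisopropylsilyl chloride, CC(C)[Si](Cl)(C(C)C)C(C)C
Why: Statistical monosilylation of a symmetrical diphenol, the excess of 1 keeping bis-silylation low; the bulky silyl ether is chosen to survive KH, n-BuLi, light and mild acid later.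

Step 2
Reactants: 2 3-(triisopropylsilyloxy)phenol; 3 trichloroethylene
Product: 6 1-[(E)-1,2-dichloroethenyloxy]-3-(triisopropylsilyloxy)benzene, via potassium phenoxide 4 (not isolated), via dichloroacetylene 5 (not isolated)
Conditions: KH (1.2 equiv), THF, 0 °C; then 3, 0 °C to rt
Reagents that add atoms: none
Why: Standard dichlorovinyl ether synthesis: base converts 3 into 5, phenoxide 4 adds anti across it, and the vinyl anion is protonated by further 3 in a chain process, which gives the (E)-ether without heating that could move the silyl group.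

Step 3
Reactants: 6 1-[(E)-1,2-dichloroethenyloxy]-3-(triisopropylsilyloxy)benzene
Product: 9 1-(ethynyloxy)-3-(triisopropylsilyloxy)benzene, via chloroethynyl ether 7 (not isolated), via lithium acetylide 8 (not isolated)
Conditions: n-BuLi (2.2 equiv), THF, −78 to −40 °C; MeOH, −78 °C; kept cold in solution and used at once
Reagents that add atoms: none
Why: Vinylic deprotonation with loss of LiCl gives 7, chlorine–lithium exchange gives 8, and cold protonation gives the terminal ynol ether (dichlorovinyl ether route to alkynyl ethers); aryl ethynyl ethers hydrate and polymerise easily, hence the neutral cold work-up.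

Step 4
Reactants: 10 prenyl bromide; 11 ethynylmagnesium bromide
Product: 12 5-methylhex-4-en-1-yne
Conditions: CuCl (5 mol %), THF, 0 °C to rt
Reagents that add atoms: none
Why: Copper-catalysed coupling of an allylic bromide with an alkynyl Grignard reagent at the primary terminus of the prenyl unit; the medium is not basic enough to isomerise the skipped enyne.

Step 5
Reactants: 12 5-methylhex-4-en-1-yne; 13 methyl 4-chloro-4-oxobutanoate
Product: 16 methyl (5E)-9-methyl-4-oxodeca-5,8-dienoate, via alkenylzirconocene chloride 14 (not isolated), via alkenylzinc chloride 15 (not isolated)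
Conditions: Cp2Zr(H)Cl, THF, rt; ZnCl2, THF, 0 °C; then 13, Pd(PPh3)4 (5 mol %), 0 °C to rt
Reagents that add atoms: none
Why: Hydrozirconation adds Zr–H syn and anti-Markovnikov to the terminal alkyne only, and transmetalation to zinc followed by Negishi acylation on zerovalent palladium gives the (E)-enone with retention; ester and skipped diene tolerate these neutral conditions.

Step 6
Reactants: 16 methyl (5E)-9-methyl-4-oxodeca-5,8-dienoate
Product: 19 methyl (5E)-3-diazo-9-methyl-4-oxodeca-5,8-dienoate, via lithium enolate 17 (not isolated), via trifluoroacetyl diketone 18 (not isolated)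
Conditions: LiN(SiMe3)2, THF, −78 °C; CF3CO2CH2CF3, −78 °C; then MeSO2N3, Et3N, H2O (1 equiv), MeCN, rt
Reagents that add atoms: methanesulfonyl azide, CS(=O)(=O)N=[N+]=[N-]
Why: Detrifluoroacetylative diazo transfer: kinetic deprotonation at −78 °C takes the only ketone α-CH2 (C3) in preference to the less acidic ester α-carbon and the γ-carbon, trifluoroacetylation activates that carbon, and azide transfer with loss of the trifluoroacetyl group gives the diazo ketone without touching the enone.

Step 7
Reactants: 19 methyl (5E)-3-diazo-9-methyl-4-oxodeca-5,8-dienoate; 9 1-(ethynyloxy)-3-(triisopropylsilyloxy)benzene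
Product: 23 methyl 2-[4-hydroxy-5-(3-methylbut-2-enyl)-2-[3-(triisopropylsilyloxy)phenoxy]phenyl]acetate, via vinylketene 20 (not isolated), via vinylcyclobutenone 21 (not isolated), via dienylketene 22 (not isolated)
Conditions: hν (300 nm), 9 (1.5 equiv), degassed ClCH2CH2Cl, rt; then 80 °C
Reagents that add atoms: none
Why: Irradiation expels N2 from 19 with 1,2-shift of the dienyl group from the carbonyl carbon to the diazo carbon (photochemical Wolff rearrangement) and gives vinylketene 20. The nucleophilic terminal carbon of 9 attacks the ketene carbonyl carbon and the ketene α-carbon bonds to the oxygen-bearing alkyne carbon, a regioselective [2+2] addition that gives 21. Four-electron electrocyclic opening of 21 gives dienylketene 22, whose thermal six-electron disrotatory electrocyclisation closes the six-membered carbocycle ring A, and tautomerisation of the cyclohexadienone gives phenol 23. The closest known reaction is the Danheiser benzannulation in its diazo ketone variant with alkoxy- and siloxyalkynes, of which the aryl ethynyl ether is a further member. Counted from 19, four ring bonds are new (C11a–C1 in the Wolff shift, C3–C4 and C4a–C11a in the [2+2] step, C2–C3 in the electrocyclisation) and two are broken; counted from 20 the number of new bonds is three. No stereocentre is formed. The selectivity that matters is the orientation of the [2+2] step, secured by the polarisation of 9 by its oxygen, which places the aryloxy group meta to the new hydroxyl with hydrogen between them, while the prenyl group on the alkene terminus of 19 ends ortho to the hydroxyl and the acetate arm para to it. The excess of 9 and the dilute, degassed solution serve to intercept 20 before it dimerises or acylates 23, and the final heating completes the two electrocyclic steps.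

Step 8
Reactants: 23 methyl 2-[4-hydroxy-5-(3-methylbut-2-enyl)-2-[3-(triisopropylsilyloxy)phenoxy]phenyl]acetate
Product: 24 methyl 2-[5-(3-methylbut-2-enyl)-4-(triisopropylsilyloxy)-2-[3-(triisopropylsilyloxy)phenoxy]phenyl]acetate
Conditions: i-Pr3SiCl, imidazole, DMF, rt
Reagents that add atoms: triisopropylsilyl chloride, CC(C)[Si](Cl)(C(C)C)C(C)C
Why: Silyl ether formation, so that both phenols carry the same fluoride-labile group and the later enolate meets no acidic OH; chloride and imidazole avoid strong acid next to the prenyl group.

Step 9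
Reactants: 24 methyl 2-[5-(3-methylbut-2-enyl)-4-(triisopropylsilyloxy)-2-[3-(triisopropylsilyloxy)phenoxy]phenyl]acetate
Product: 26 2-[5-(3-methylbut-2-enyl)-4-(triisopropylsilyloxy)-2-[3-(triisopropylsilyloxy)phenoxy]phenyl]acetic acid, via trimethylstannyl ester 25 (not isolated)
Conditions: Me3SnOH, ClCH2CH2Cl, 80 °C; then cold 0.1 M aq HCl wash
Reagents that add atoms: trimethyltin hydroxide, C[Sn](C)(C)O
Why: Me3SnOH cleaves methyl esters through a tin carboxylate under neutral conditions, which spares the two aryl silyl ethers that aqueous hydroxide could attack; the brief cold acid wash frees the acid.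

Step 10
Reactants: 26 2-[5-(3-methylbut-2-enyl)-4-(triisopropylsilyloxy)-2-[3-(triisopropylsilyloxy)phenoxy]phenyl]acetic acid
Product: 28 2-(3-methylbut-2-enyl)-3,7-bis(triisopropylsilyloxy)dibenzo[b,f]oxepin-10(11H)-one, via mixed anhydride 27 (not isolated)
Conditions: (CF3CO)2O, CH2Cl2, 0 °C to rt; aq NaHCO3
Reagents that add atoms: none
Why: Intramolecular Friedel–Crafts acylation through the mixed trifluoroacetic anhydride: ring C is attacked at the carbon ortho to the bridging oxygen and para to the silyloxy group (the other ortho carbon lies between two oxygens and is shielded by the silyl group), which closes seven-membered ring B without a metal halide that would endanger the prenyl alkene.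

Step 11
Reactants: 29 nerol
Product: 30 [(2S,3R)-3-methyl-3-(4-methylpent-3-enyl)oxiran-2-yl]methanol
Conditions: Ti(OiPr)4 (5 mol %), L-(+)-diethyl tartrate (6 mol %), t-BuOOH, 4 Å molecular sieves, CH2Cl2, −20 °C
Reagents that add atoms: tert-butyl hydroperoxide, CC(C)(C)OO
Why: Sharpless asymmetric epoxidation: the allylic hydroxyl confines oxidation to the 2,3-alkene, the L-(+)-tartrate is the ligand that leads to the (2S) series of epoxy alcohols, and the (Z) geometry translates into the cis-epoxide (2S,3R), which stores both ring D stereocentres.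

Step 12
Reactants: 30 [(2S,3R)-3-methyl-3-(4-methylpent-3-enyl)oxiran-2-yl]methanol
Product: 31 [(2S,3R)-3-methyl-3-(4-methylpent-3-enyl)oxiran-2-yl]methyl trifluoromethanesulfonate
Conditions: Tf2O, 2,6-lutidine, CH2Cl2, −78 °C; used at once
Reagents that add atoms: trifluoromethanesulfonic anhydride, O=S(=O)(OS(=O)(=O)C(F)(F)F)C(F)(F)F
Why: Sulfonylation of the primary alcohol with a hindered base; the epoxy triflate is a primary electrophile reactive enough for a ketone enolate at −78 °C, and neither stereocentre is touched.

Step 13
Reactants: 28 2-(3-methylbut-2-enyl)-3,7-bis(triisopropylsilyloxy)dibenzo[b,f]oxepin-10(11H)-one; 31 [(2S,3R)-3-methyl-3-(4-methylpent-3-enyl)oxiran-2-yl]methyl trifluoromethanesulfonate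
Product: 33 11-[[(2S,3R)-3-methyl-3-(4-methylpent-3-enyl)oxiran-2-yl]methyl]-2-(3-methylbut-2-enyl)-3,7-bis(triisopropylsilyloxy)dibenzo[b,f]oxepin-10(11H)-one (both C11 epimers), via lithium enolate 32 (not isolated)
Conditions: LiN(SiMe3)2 (1.0 equiv), THF, −78 °C; then 31, −78 to −30 °C; cold NH4Cl quench
Reagents that add atoms: none
Why: Enolate alkylation: C11 is the only enolisable position, and its lithium enolate should displace the primary triflate by SN2 faster than it attacks the trisubstituted epoxide; lithium in THF without polar additives favours carbon over oxygen, one equivalent of base and the cold quench keep 33 from re-enolising, and the C11 configuration is left open because C11 becomes sp2 next.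

Step 14
Reactants: 33 11-[[(2S,3R)-3-methyl-3-(4-methylpent-3-enyl)oxiran-2-yl]methyl]-2-(3-methylbut-2-enyl)-3,7-bis(triisopropylsilyloxy)dibenzo[b,f]oxepin-10(11H)-one
Product: 34 3,7-bis(triisopropylsilyl) ether of 35
Conditions: BF3·OEt2 (0.2 equiv), CH2Cl2, −78 to −40 °C; aq NaHCO3
Reagents that add atoms: none
Why: Lewis-acid-promoted 6-endo opening of a trisubstituted epoxide by a carbonyl oxygen: the C10 oxygen attacks the tertiary epoxide carbon from the back (inversion, R to S), the oxocarbenium ion loses the doubly activated C11 proton to give the conjugated enol ether, and the carbinol carbon keeps its (S) configuration as the former epoxide C–O bond; both C11 epimers converge, and the closure is an isomerisation in which no water is lost.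

Step 15
Reactants: 34 3,7-bis(triisopropylsilyl) ether of 35
Product: 35 target
Conditions: Bu4NF, AcOH, THF, 0 °C
Reagents that add atoms: none
Why: Fluoride-mediated desilylation of both aryl silyl ethers; the acetic acid buffer keeps the medium near neutral so that the enol ether, the prenyl groups and the free phenols see neither strong base nor acid.

## Compound list

1 | resorcinol | Oc1cccc(O)c1 | starting material
2 | 3-(triisopropylsilyloxy)phenol | Oc1cccc(O[Si](C(C)C)(C(C)C)C(C)C)c1 | intermediate
3 | trichloroethylene | ClC=C(Cl)Cl | starting material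
4 | potassium 3-(triisopropylsilyloxy)phenoxide | [K+].[O-]c1cccc(O[Si](C(C)C)(C(C)C)C(C)C)c1 | intermediate
5 | dichloroacetylene | ClC#CCl | intermediate
6 | 1-[(E)-1,2-dichloroethenyloxy]-3-(triisopropylsilyloxy)benzene | Cl/C=C(/Cl)Oc1cccc(O[Si](C(C)C)(C(C)C)C(C)C)c1 | intermediate
7 | 1-(chloroethynyloxy)-3-(triisopropylsilyloxy)benzene | ClC#COc1cccc(O[Si](C(C)C)(C(C)C)C(C)C)c1 | intermediate
8 | lithium 2-[3-(triisopropylsilyloxy)phenoxy]ethynide | [Li]C#COc1cccc(O[Si](C(C)C)(C(C)C)C(C)C)c1 | intermediate
9 | 1-(ethynyloxy)-3-(triisopropylsilyloxy)benzene | C#COc1cccc(O[Si](C(C)C)(C(C)C)C(C)C)c1 | intermediate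
10 | prenyl bromide (1-bromo-3-methylbut-2-ene) | CC(C)=CCBr | starting material
11 | ethynylmagnesium bromide | C#C[Mg]Br | starting material
12 | 5-methylhex-4-en-1-yne | C#CCC=C(C)C | intermediate
13 | methyl 4-chloro-4-oxobutanoate | COC(=O)CCC(=O)Cl | starting material
14 | chlorobis(cyclopentadienyl)[(1E)-5-methylhexa-1,4-dienyl]zirconium | CC(C)=CC/C=C/[Zr](Cl)(C1C=CC=C1)C1C=CC=C1 | intermediate
15 | chloro[(1E)-5-methylhexa-1,4-dienyl]zinc | CC(C)=CC/C=C/[Zn]Cl | intermediate
16 | methyl (5E)-9-methyl-4-oxodeca-5,8-dienoate | COC(=O)CCC(=O)/C=C/CC=C(C)C | intermediate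
17 | lithium enolate of 16 (C3=C4, O–Li on C4) | COC(=O)CC=C(O[Li])/C=C/CC=C(C)C | intermediate
18 | methyl (5E)-9-methyl-4-oxo-3-(2,2,2-trifluoroacetyl)deca-5,8-dienoate | COC(=O)CC(C(=O)C(F)(F)F)C(=O)/C=C/CC=C(C)C | intermediate
19 | methyl (5E)-3-diazo-9-methyl-4-oxodeca-5,8-dienoate | COC(=O)CC(=[N+]=[N-])C(=O)/C=C/CC=C(C)C | intermediate
20 | methyl (4E)-8-methyl-3-(oxomethylidene)nona-4,7-dienoate | COC(=O)CC(=C=O)/C=C/CC=C(C)C | intermediate
21 | methyl 2-[1-[(1E)-5-methylhexa-1,4-dienyl]-4-oxo-2-[3-(triisopropylsilyloxy)phenoxy]cyclobut-2-en-1-yl]acetate (racemic) | COC(=O)CC1(/C=C/CC=C(C)C)C(=O)C=C1Oc1cccc(O[Si](C(C)C)(C(C)C)C(C)C)c1 | intermediate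
22 | methyl (4E)-8-methyl-3-[3-oxo-1-[3-(triisopropylsilyloxy)phenoxy]prop-2-enylidene]nona-4,7-dienoate, ketenyl group cis to the C4 alkene | O=C=C/C(Oc1cccc(O[Si](C(C)C)(C(C)C)C(C)C)c1)=C(CC(=O)OC)\C=C\CC=C(C)C | intermediate
23 | methyl 2-[4-hydroxy-5-(3-methylbut-2-enyl)-2-[3-(triisopropylsilyloxy)phenoxy]phenyl]acetate | COC(=O)Cc1cc(CC=C(C)C)c(O)cc1Oc1cccc(O[Si](C(C)C)(C(C)C)C(C)C)c1 | intermediate
24 | methyl 2-[5-(3-methylbut-2-enyl)-4-(triisopropylsilyloxy)-2-[3-(triisopropylsilyloxy)phenoxy]phenyl]acetate | COC(=O)Cc1cc(CC=C(C)C)c(O[Si](C(C)C)(C(C)C)C(C)C)cc1Oc1cccc(O[Si](C(C)C)(C(C)C)C(C)C)c1 | intermediate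
25 | trimethylstannyl ester of 26 | C[Sn](C)(C)OC(=O)Cc1cc(CC=C(C)C)c(O[Si](C(C)C)(C(C)C)C(C)C)cc1Oc1cccc(O[Si](C(C)C)(C(C)C)C(C)C)c1 | intermediate
26 | 2-[5-(3-methylbut-2-enyl)-4-(triisopropylsilyloxy)-2-[3-(triisopropylsilyloxy)phenoxy]phenyl]acetic acid | OC(=O)Cc1cc(CC=C(C)C)c(O[Si](C(C)C)(C(C)C)C(C)C)cc1Oc1cccc(O[Si](C(C)C)(C(C)C)C(C)C)c1 | intermediate
27 | mixed anhydride of 26 with trifluoroacetic acid | O=C(Cc1cc(CC=C(C)C)c(O[Si](C(C)C)(C(C)C)C(C)C)cc1Oc1cccc(O[Si](C(C)C)(C(C)C)C(C)C)c1)OC(=O)C(F)(F)F | intermediate
28 | 2-(3-methylbut-2-enyl)-3,7-bis(triisopropylsilyloxy)dibenzo[b,f]oxepin-10(11H)-one | O=C1Cc2cc(CC=C(C)C)c(O[Si](C(C)C)(C(C)C)C(C)C)cc2Oc2cc(O[Si](C(C)C)(C(C)C)C(C)C)ccc21 | intermediate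
29 | nerol, (2Z)-3,7-dimethylocta-2,6-dien-1-ol | CC(C)=CCC/C(C)=C\CO | starting material
30 | [(2S,3R)-3-methyl-3-(4-methylpent-3-enyl)oxiran-2-yl]methanol | OC[C@@H]1O[C@]1(C)CCC=C(C)C | intermediate
31 | [(2S,3R)-3-methyl-3-(4-methylpent-3-enyl)oxiran-2-yl]methyl trifluoromethanesulfonate | O=S(=O)(OC[C@@H]1O[C@]1(C)CCC=C(C)C)C(F)(F)F | intermediate
32 | lithium enolate of 28 (C10=C11, O–Li on C10) | [Li]OC1=Cc2cc(CC=C(C)C)c(O[Si](C(C)C)(C(C)C)C(C)C)cc2Oc2cc(O[Si](C(C)C)(C(C)C)C(C)C)ccc21 | intermediate
33 | 11-[[(2S,3R)-3-methyl-3-(4-methylpent-3-enyl)oxiran-2-yl]methyl]-2-(3-methylbut-2-enyl)-3,7-bis(triisopropylsilyloxy)dibenzo[b,f]oxepin-10(11H)-one, both C11 epimers | O=C1C(C[C@@H]2O[C@]2(C)CCC=C(C)C)c2cc(CC=C(C)C)c(O[Si](C(C)C)(C(C)C)C(C)C)cc2Oc2cc(O[Si](C(C)C)(C(C)C)C(C)C)ccc21 | intermediate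
34 | 3,7-bis(triisopropylsilyl) ether of 35: (2S,3S)-3-hydroxy-2-methyl-2-(4-methylpent-3-enyl)-3,4-dihydro-2H-pyran fused across C10=C11 of 2-(3-methylbut-2-enyl)-3,7-bis(triisopropylsilyloxy)dibenzo[b,f]oxepine, pyran O on C10 | CC(C)=CCC[C@]1(C)OC2=C(C[C@@H]1O)c1cc(CC=C(C)C)c(O[Si](C(C)C)(C(C)C)C(C)C)cc1Oc1cc(O[Si](C(C)C)(C(C)C)C(C)C)ccc12 | intermediate
35 | target: (2S,3S)-3-hydroxy-2-methyl-2-(4-methylpent-3-enyl)-3,4-dihydro-2H-pyran fused across C10=C11 of 2-(3-methylbut-2-enyl)dibenzo[b,f]oxepine-3,7-diol, pyran O on C10, pyran CH2 on C11 | CC(C)=CCC[C@]1(C)OC2=C(C[C@@H]1O)c1cc(CC=C(C)C)c(O)cc1Oc1cc(O)ccc12 | target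

## Step count and least certain steps

Total: 15 steps. Longest linear sequence: 10 steps (steps 1–3, 7–10, 13–15 from resorcinol; equally steps 4–6, 7–10, 13–15 from prenyl bromide). The epoxide branch (steps 11–12) joins at step 13.

Step 7 (key step). The most likely failure is that ketene 20 is not intercepted efficiently. The aryloxy group is a weaker donor than the alkoxy and siloxy groups of the established alkyne partners, so dimerisation of the ketene, its capture by the product phenol and light-induced polymerisation of 9 can take over. In addition, part of the excited diazo ketone may lose nitrogen to a free carbene that undergoes 1,2-hydride shift from the CH2CO2Me arm instead of the Wolff shift. The fallback sets out from 19 and returns at 24; it takes the diaryl ether bond out of the annulation. Compound 19 is irradiated with tert-butyl ethynyl ether, an alkyl ynol ether of the proven class. Through tert-butoxy vinylcyclobutenone F1 and tert-butoxy dienylketene F2 this should give methyl 2-[2-tert-butoxy-4-hydroxy-5-(3-methylbut-2-enyl)phenyl]acetate F3. Silylation (i-Pr3SiCl, imidazole) gives the triisopropylsilyl ether F4, and brief treatment with CF3CO2H in CH2Cl2 at 0 °C removes the tert-butyl group to give phenol F5. Chan–Lam coupling of F5 with [3-(triisopropylsilyloxy)phenyl]boronic acid F6 (from 3-hydroxyphenylboronic acid and i-Pr3SiCl) under Cu(OAc)2, pyridine and air then gives 24.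

Step 14. The most likely failure is opening of the epoxide at the wrong carbon (5-exo attack of the carbonyl oxygen at the secondary centre). A second risk is ionisation to an open tertiary cation, with loss of configuration or hydride shift to a ketone (Meinwald rearrangement). The cause is that the regiochemistry rests only on the electronic preference for the tertiary carbon. The fallback sets out from 30 and 28 and returns at 35; it makes the tertiary C–O bond first and closes ring D with retention.
- Aqueous HClO4 in THF opens 30 at the tertiary carbon with inversion to (2S,3S)-3,7-dimethyloct-6-ene-1,2,3-triol F7.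
- Pivaloyl chloride and pyridine acylate the primary hydroxyl to give the pivalate F8.
- t-BuMe2SiCl and imidazole silylate the secondary hydroxyl to give the silyl ether F9, and Et3SiOTf with 2,6-lutidine the tertiary one to give the bis-silyl ether F10.
- i-Bu2AlH removes the pivalate to give the primary alcohol F11, and Tf2O with 2,6-lutidine gives the triflate F12.
- Alkylation of enolate 32 with F12 gives the ketone F13.
- Pyridinium p-toluenesulfonate in MeOH removes the triethylsilyl group to give the hydroxy ketone F14. Warming with the same acid in toluene over molecular sieves closes ring D by hemiketalisation and loss of water to the tert-butyldimethylsilyl ether F15; only the tertiary hydroxyl is free, so only the six-membered ring can form.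
- Bu4NF and AcOH remove all three silyl groups and give 35.

Step 13. The most likely failure is alkylation at the enolate oxygen, because the triflate is a hard electrophile and the enolate is delocalised into ring A. A second risk is proton transfer between product and enolate, leading to double alkylation. The fallback sets out from 28 and returns at 33. Compound 28 is condensed with Me2NNH2 to the N,N-dimethylhydrazone F16. LiN(i-Pr)2 gives the lithium aza-enolate F17, which reacts with carbon electrophiles at carbon only. Reaction with 31 gives the alkylated hydrazone F18, and hydrolysis with Cu(OAc)2 in aqueous THF returns 33.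

Step 10. The most likely failure is addition of the liberated trifluoroacetic acid to the prenyl alkene, or acid-induced loss of the ring A silyl group followed by closure of the freed phenol onto the prenyl group; acylation may also be slow without a stronger acid. The fallback sets out from 26 and returns at 28. Compound 26 is coupled with Me2NH (carbodiimide) to the N,N-dimethylamide F19. Activation with Tf2O and 2-chloropyridine at −78 °C, in a medium buffered by the pyridine, gives an iminium electrophile that attacks the same ring C carbon (intramolecular Vilsmeier–Haack-type acylation) to give the enamine F20. Mild aqueous work-up hydrolyses F20 to 28.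

## Further compounds

F1 | step 7 | methyl 2-[2-tert-butoxy-1-[(1E)-5-methylhexa-1,4-dienyl]-4-oxocyclobut-2-en-1-yl]acetate | COC(=O)CC1(/C=C/CC=C(C)C)C(=O)C=C1OC(C)(C)C
F2 | step 7 | methyl (4E)-3-(1-tert-butoxy-3-oxoprop-2-enylidene)-8-methylnona-4,7-dienoate | O=C=C/C(OC(C)(C)C)=C(CC(=O)OC)\C=C\CC=C(C)C
F3 | step 7 | methyl 2-[2-tert-butoxy-4-hydroxy-5-(3-methylbut-2-enyl)phenyl]acetate | COC(=O)Cc1cc(CC=C(C)C)c(O)cc1OC(C)(C)C
F4 | step 7 | methyl 2-[2-tert-butoxy-5-(3-methylbut-2-enyl)-4-(triisopropylsilyloxy)phenyl]acetate | COC(=O)Cc1cc(CC=C(C)C)c(O[Si](C(C)C)(C(C)C)C(C)C)cc1OC(C)(C)C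
F5 | step 7 | methyl 2-[2-hydroxy-5-(3-methylbut-2-enyl)-4-(triisopropylsilyloxy)phenyl]acetate | COC(=O)Cc1cc(CC=C(C)C)c(O[Si](C(C)C)(C(C)C)C(C)C)cc1O
F6 | step 7 | [3-(triisopropylsilyloxy)phenyl]boronic acid | OB(O)c1cccc(O[Si](C(C)C)(C(C)C)C(C)C)c1
F7 | step 14 | (2S,3S)-3,7-dimethyloct-6-ene-1,2,3-triol | OC[C@H](O)[C@@](C)(O)CCC=C(C)C
F8 | step 14 | (2S,3S)-2,3-dihydroxy-3,7-dimethyloct-6-enyl pivalate | CC(C)(C)C(=O)OC[C@H](O)[C@@](C)(O)CCC=C(C)C
F9 | step 14 | (2S,3S)-2-(tert-butyldimethylsilyloxy)-3-hydroxy-3,7-dimethyloct-6-enyl pivalate | CC(C)(C)C(=O)OC[C@H](O[Si](C)(C)C(C)(C)C)[C@@](C)(O)CCC=C(C)C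
F10 | step 14 | (2S,3S)-2-(tert-butyldimethylsilyloxy)-3,7-dimethyl-3-(triethylsilyloxy)oct-6-enyl pivalate | CC(C)(C)C(=O)OC[C@H](O[Si](C)(C)C(C)(C)C)[C@@](C)(O[Si](CC)(CC)CC)CCC=C(C)C
F11 | step 14 | (2S,3S)-2-(tert-butyldimethylsilyloxy)-3,7-dimethyl-3-(triethylsilyloxy)oct-6-en-1-ol | OC[C@H](O[Si](C)(C)C(C)(C)C)[C@@](C)(O[Si](CC)(CC)CC)CCC=C(C)C
F12 | step 14 | (2S,3S)-2-(tert-butyldimethylsilyloxy)-3,7-dimethyl-3-(triethylsilyloxy)oct-6-enyl trifluoromethanesulfonate | O=S(=O)(OC[C@H](O[Si](C)(C)C(C)(C)C)[C@@](C)(O[Si](CC)(CC)CC)CCC=C(C)C)C(F)(F)F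
F13 | step 14 | 11-[(2S,3S)-2-(tert-butyldimethylsilyloxy)-3,7-dimethyl-3-(triethylsilyloxy)oct-6-enyl]-2-(3-methylbut-2-enyl)-3,7-bis(triisopropylsilyloxy)dibenzo[b,f]oxepin-10(11H)-one | O=C1C(C[C@H](O[Si](C)(C)C(C)(C)C)[C@@](C)(O[Si](CC)(CC)CC)CCC=C(C)C)c2cc(CC=C(C)C)c(O[Si](C(C)C)(C(C)C)C(C)C)cc2Oc2cc(O[Si](C(C)C)(C(C)C)C(C)C)ccc21
F14 | step 14 | 11-[(2S,3S)-2-(tert-butyldimethylsilyloxy)-3-hydroxy-3,7-dimethyloct-6-enyl]-2-(3-methylbut-2-enyl)-3,7-bis(triisopropylsilyloxy)dibenzo[b,f]oxepin-10(11H)-one | O=C1C(C[C@H](O[Si](C)(C)C(C)(C)C)[C@@](C)(O)CCC=C(C)C)c2cc(CC=C(C)C)c(O[Si](C(C)C)(C(C)C)C(C)C)cc2Oc2cc(O[Si](C(C)C)(C(C)C)C(C)C)ccc21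
F15 | step 14 | tert-butyldimethylsilyl ether of 34 at the ring D hydroxyl | CC(C)=CCC[C@]1(C)OC2=C(C[C@@H]1O[Si](C)(C)C(C)(C)C)c1cc(CC=C(C)C)c(O[Si](C(C)C)(C(C)C)C(C)C)cc1Oc1cc(O[Si](C(C)C)(C(C)C)C(C)C)ccc12
F16 | step 13 | N,N-dimethylhydrazone of 28 | CN(C)N=C1Cc2cc(CC=C(C)C)c(O[Si](C(C)C)(C(C)C)C(C)C)cc2Oc2cc(O[Si](C(C)C)(C(C)C)C(C)C)ccc21
F17 | step 13 | lithium aza-enolate of F16 | [Li]N(N(C)C)C1=Cc2cc(CC=C(C)C)c(O[Si](C(C)C)(C(C)C)C(C)C)cc2Oc2cc(O[Si](C(C)C)(C(C)C)C(C)C)ccc21
F18 | step 13 | N,N-dimethylhydrazone of 33 | CN(C)N=C1C(C[C@@H]2O[C@]2(C)CCC=C(C)C)c2cc(CC=C(C)C)c(O[Si](C(C)C)(C(C)C)C(C)C)cc2Oc2cc(O[Si](C(C)C)(C(C)C)C(C)C)ccc21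
F19 | step 10 | N,N-dimethyl-2-[5-(3-methylbut-2-enyl)-4-(triisopropylsilyloxy)-2-[3-(triisopropylsilyloxy)phenoxy]phenyl]acetamide | CN(C)C(=O)Cc1cc(CC=C(C)C)c(O[Si](C(C)C)(C(C)C)C(C)C)cc1Oc1cccc(O[Si](C(C)C)(C(C)C)C(C)C)c1
F20 | step 10 | N,N-dimethyl-2-(3-methylbut-2-enyl)-3,7-bis(triisopropylsilyloxy)dibenzo[b,f]oxepin-10-amine | CN(C)C1=Cc2cc(CC=C(C)C)c(O[Si](C(C)C)(C(C)C)C(C)C)cc2Oc2cc(O[Si](C(C)C)(C(C)C)C(C)C)ccc21
A1 | alternative 1 | (5S,6S)-5-(tert-butyldimethylsilyloxy)-3-[2-hydroxy-4-(methoxymethoxy)-5-(3-methylbut-2-enyl)phenyl]-6-methyl-6-(4-methylpent-3-enyl)tetrahydropyran-2-one | O=C1O[C@@](C)(CCC=C(C)C)[C@@H](O[Si](C)(C)C(C)(C)C)CC1c1cc(CC=C(C)C)c(OCOC)cc1O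
A2 | alternative 1 | 3-chloro-5-(methoxymethoxy)-2-(trimethylsilyl)phenyl trifluoromethanesulfonate | COCOc1cc(Cl)c([Si](C)(C)C)c(OS(=O)(=O)C(F)(F)F)c1
A3 | alternative 1 | protected tetracycle with chlorine at C9, methoxymethyl ethers at C3 and C7, silyl ether at the ring D hydroxyl | CC(C)=CCC[C@]1(C)OC2=C(C[C@@H]1O[Si](C)(C)C(C)(C)C)c1cc(CC=C(C)C)c(OCOC)cc1Oc1cc(OCOC)cc(Cl)c12
A4 | alternative 2 | (3S,4S)-1-[2-bromo-4-(tert-butyldimethylsilyloxy)-5-(3-methylbut-2-enyl)phenyl]-3-(tert-butyldimethylsilyloxy)-4,8-dimethyl-1-oxonon-7-en-4-yl 2,4-bis(tert-butyldimethylsilyloxy)benzoate | CC(C)=CCC[C@](C)(OC(=O)c1ccc(O[Si](C)(C)C(C)(C)C)cc1O[Si](C)(C)C(C)(C)C)[C@@H](O[Si](C)(C)C(C)(C)C)CC(=O)c1cc(CC=C(C)C)c(O[Si](C)(C)C(C)(C)C)cc1Br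
A5 | alternative 2 | (2S,3S)-5-[2-bromo-4-(tert-butyldimethylsilyloxy)-5-(3-methylbut-2-enyl)phenyl]-6-[2,4-bis(tert-butyldimethylsilyloxy)phenyl]-3-(tert-butyldimethylsilyloxy)-2-methyl-2-(4-methylpent-3-enyl)-3,4-dihydro-2H-pyran | CC(C)=CCC[C@]1(C)OC(c2ccc(O[Si](C)(C)C(C)(C)C)cc2O[Si](C)(C)C(C)(C)C)=C(C[C@@H]1O[Si](C)(C)C(C)(C)C)c1cc(CC=C(C)C)c(O[Si](C)(C)C(C)(C)C)cc1Br
A6 | alternative 3 | 9-[(3S,4S)-1,1-dibromo-3-(tert-butyldimethylsilyloxy)-4,8-dimethyl-4-(triethylsilyloxy)non-7-enyl]-3,6-bis(tert-butyldimethylsilyloxy)xanthen-9-ol | CC(C)=CCC[C@](C)(O[Si](CC)(CC)CC)[C@@H](O[Si](C)(C)C(C)(C)C)CC(Br)(Br)C1(O)c2ccc(O[Si](C)(C)C(C)(C)C)cc2Oc2cc(O[Si](C)(C)C(C)(C)C)ccc21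
A7 | alternative 3 | 11-[(2S,3S)-2-(tert-butyldimethylsilyloxy)-3,7-dimethyl-3-(triethylsilyloxy)oct-6-enyl]-3,7-bis(tert-butyldimethylsilyloxy)dibenzo[b,f]oxepin-10(11H)-one | CC(C)=CCC[C@](C)(O[Si](CC)(CC)CC)[C@@H](O[Si](C)(C)C(C)(C)C)CC1C(=O)c2ccc(O[Si](C)(C)C(C)(C)C)cc2Oc2cc(O[Si](C)(C)C(C)(C)C)ccc12
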